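Everything rests on disconnecting C2–C3 of ring C. C2 is bonded to O1 and to ring B, so it is derived from the benzylic CH2 of an aryl 4-silyloxybenzyl ether on O1; C3, next to the C4 ketone, is derived from a diazo carbon. A chiral dirhodium carboxylate converts the diazo ketone into a carbene that inserts into one of the two enantiotopic benzylic C–H bonds, which in one operation closes ring C and sets the (2S) centre. The precursor is a diazomethyl aryl ketone whose ring A carries the geranyl group between two silyl ethers and, on the other ortho oxygen, the 4-silyloxybenzyl group; fluoride then unveils the three phenols.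

Key step: step 7

Abbreviations: TBS = tert-butyldimethylsilyl; geranyl = (2E)-3,7-dimethylocta-2,6-dien-1-yl.

Assumption: Rh2(PTTL)4 is taken as the enantiomer that gives the (2S) product in the key step; a test run shows which of the two mirror-image catalysts this is.

Step 1
Reactants: 1 2,4,6-trihydroxyacetophenone; 2 geranyl bromide
Product: 3 3-geranyl-2,4,6-trihydroxyacetophenone
Conditions: DBU, THF, 0 °C to rt (1 in excess)
Reagents that add atoms: geranyl bromide (2), CC(C)=CCC/C(C)=C/CBr
Why: C-alkylation of an ambident phloroglucinol phenoxide (SN2 at the allylic bromide) should give a single mono-C-geranyl isomer because the two free ring carbons of 1 are equivalent, direct displacement keeps the E double bond, and the excess of 1 holds back double alkylation.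

Step 2
Reactants: 3 3-geranyl-2,4,6-trihydroxyacetophenone
Product: 4 1-[4-(TBSO)-3-geranyl-2,6-dihydroxyphenyl]ethanone
Conditions: TBSCl (1.05 equiv), imidazole, DMF, −20 to 0 °C
Reagents that add atoms: tert-butyldimethylsilyl chloride, CC(C)(C)[Si](C)(C)Cl
Why: Chemoselective O-silylation should take the hydroxyl para to the acetyl group first, since it is the most acidic and the only one not engaged with the carbonyl group.

Step 3
Reactants: 5 4-(TBSO)benzaldehyde
Product: 6 4-(TBSO)benzyl alcohol
Conditions: NaBH4, MeOH, 0 °C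
Reagents that add atoms: none
Why: Borohydride reduction of an aromatic aldehyde gives the benzylic alcohol and leaves the aryl silyl ether untouched at 0 °C.

Step 4
Reactants: 4 1-[4-(TBSO)-3-geranyl-2,6-dihydroxyphenyl]ethanone; 6 4-(TBSO)benzyl alcohol
Product: 7 1-{4-(TBSO)-6-[4-(TBSO)benzyloxy]-3-geranyl-2-hydroxyphenyl}ethanone
Conditions: PPh3, DIAD, THF, 0 °C to rt
Reagents that add atoms: 4-(TBSO)benzyl alcohol (6), OCc1ccc(O[Si](C)(C)C(C)(C)C)cc1
Why: Mitsunobu etherification should occur at the ortho hydroxyl next to the ring hydrogen, which is less crowded and more weakly hydrogen-bonded than the one wedged between geranyl and acetyl, while the neutral medium spares the silyl ethers and the remaining hydroxyl, locked to the carbonyl group, resists a second alkylation.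

Step 5
Reactants: 7 1-{4-(TBSO)-6-[4-(TBSO)benzyloxy]-3-geranyl-2-hydroxyphenyl}ethanone
Product: 8 1-{2,4-bis(TBSO)-6-[4-(TBSO)benzyloxy]-3-geranylphenyl}ethanone
Conditions: TBSOTf, 2,6-lutidine, CH2Cl2, −40 to 0 °C
Reagents that add atoms: tert-butyldimethylsilyl triflate, CC(C)(C)[Si](C)(C)OS(=O)(=O)C(F)(F)F
Why: O-silylation with a silyl triflate is electrophilic enough to cap the crowded, hydrogen-bonded hydroxyl, while 2,6-lutidine at low temperature is too weak a base to convert the methyl ketone into its silyl enol ether.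

Step 6
Reactants: 8 1-{2,4-bis(TBSO)-6-[4-(TBSO)benzyloxy]-3-geranylphenyl}ethanone
Product: 10 2-diazo-1-{2,4-bis(TBSO)-6-[4-(TBSO)benzyloxy]-3-geranylphenyl}ethanone, via trifluoroacetyl diketone 9 (not isolated)
Conditions: LiN(SiMe3)2, THF, −78 °C; CF3CO2CH2CF3, −78 °C; aq. NH4Cl, crude 9 carried on; then p-ABSA, Et3N, H2O (1 equiv), MeCN, rt
Reagents that add atoms: 4-acetamidobenzenesulfonyl azide (p-ABSA, gives the two diazo nitrogens), CC(=O)Nc1ccc(cc1)S(=O)(=O)N=[N+]=[N-]; 2,2,2-trifluoroethyl trifluoroacetate (gives the CF3CO group of 9 only), O=C(OCC(F)(F)F)C(F)(F)F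
Why: Detrifluoroacetylative diazo transfer (a Regitz-type diazo transfer) should work because the kinetic lithium enolate of the methyl ketone, the only enolisable site, undergoes Claisen trifluoroacetylation and the activated 1,3-diketone 9 then takes the diazo group from the sulfonyl azide while the trifluoroacetyl group passes to the sulfonamide nitrogen.

Step 7
Reactants: 10 2-diazo-1-{2,4-bis(TBSO)-6-[4-(TBSO)benzyloxy]-3-geranylphenyl}ethanone
Product: 11 (2S)-5,7-bis(TBSO)-2-[4-(TBSO)phenyl]-6-geranylchroman-4-one
Conditions: Rh2(PTTL)4 (2 mol %, the one enantiomer that gives 11), toluene, 4 Å MS, 0 °C to rt, slow addition of 10 (about 0.01 M)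
Reagents that add atoms: none
Why: Rh2(PTTL)4 expels N2 from 10 to give an electrophilic rhodium carbene at C3, which takes up the hydridic benzylic C–H bond next to O1 in a concerted but asynchronous three-centre insertion that forms C2–C3 and releases the catalyst. The closest known reaction type is the dirhodium carboxylate-catalysed enantioselective intramolecular C–H insertion of 2-alkoxyaryl diazomethyl ketones to 2-substituted chroman-4-ones. Ring C closes as a six-membered ring by 1,6-insertion, because the atom in the 1,5-position is O1 and bears no hydrogen. The C2 centre is set by the catalyst alone: the chiral wall of phthalimido groups around the carbene should let only one of the two enantiotopic benzylic hydrogens reach C3 with ring B pseudo-equatorial. The step needs insertion to win over attack on O1 (oxonium ylide, then 1,2-benzyl shift to a benzofuran-3-one) and over reaction with the geranyl alkenes; the substrate secures this because the O1 lone pairs are delocalised into ring A and crowded, the benzylic C–H bond is made strongly hydridic by O1 and the 4-silyloxyphenyl ring, the silyl ethers offer no activated C–H bond within reach, the nearer alkene sits meta to the acyl group and cannot reach C3, and slow addition at high dilution suppresses intermolecular cyclopropanation.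

Step 8
Reactants: 11 (2S)-5,7-bis(TBSO)-2-[4-(TBSO)phenyl]-6-geranylchroman-4-one
Product: 12 bonannione A, (2S)-6-geranyl-5,7-dihydroxy-2-(4-hydroxyphenyl)chroman-4-one
Conditions: Et3N·3HF, THF, 0 °C to rt; pH 7 phosphate buffer work-up
Reagents that add atoms: none
Why: Fluoride-driven cleavage of the three aryl silyl ethers with a weakly acidic amine hydrofluoride keeps the freed phenols protonated, so no phenoxide arises that could open ring C by beta-elimination of O1 and racemise C2, and the medium is too weakly acidic to cyclise the geranyl chain onto the neighbouring hydroxyls.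

Compound list
1 | 2,4,6-trihydroxyacetophenone | CC(=O)c1c(O)cc(O)cc1O | starting material
2 | geranyl bromide, (2E)-1-bromo-3,7-dimethylocta-2,6-diene | CC(C)=CCC/C(C)=C/CBr | starting material
3 | 3-geranyl-2,4,6-trihydroxyacetophenone | CC(C)=CCC/C(C)=C/Cc1c(O)cc(O)c(C(C)=O)c1O | intermediate
4 | 1-[4-(TBSO)-3-geranyl-2,6-dihydroxyphenyl]ethanone | CC(C)=CCC/C(C)=C/Cc1c(O[Si](C)(C)C(C)(C)C)cc(O)c(C(C)=O)c1O | intermediate
5 | 4-(tert-butyldimethylsilyloxy)benzaldehyde | O=Cc1ccc(O[Si](C)(C)C(C)(C)C)cc1 | starting material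
6 | 4-(tert-butyldimethylsilyloxy)benzyl alcohol | OCc1ccc(O[Si](C)(C)C(C)(C)C)cc1 | intermediate
7 | 1-{4-(TBSO)-6-[4-(TBSO)benzyloxy]-3-geranyl-2-hydroxyphenyl}ethanone | CC(C)=CCC/C(C)=C/Cc1c(O[Si](C)(C)C(C)(C)C)cc(OCc2ccc(O[Si](C)(C)C(C)(C)C)cc2)c(C(C)=O)c1O | intermediate
8 | 1-{2,4-bis(TBSO)-6-[4-(TBSO)benzyloxy]-3-geranylphenyl}ethanone | CC(C)=CCC/C(C)=C/Cc1c(O[Si](C)(C)C(C)(C)C)cc(OCc2ccc(O[Si](C)(C)C(C)(C)C)cc2)c(C(C)=O)c1O[Si](C)(C)C(C)(C)C | intermediate
9 | 1-{2,4-bis(TBSO)-6-[4-(TBSO)benzyloxy]-3-geranylphenyl}-4,4,4-trifluorobutane-1,3-dione (not isolated) | CC(C)=CCC/C(C)=C/Cc1c(O[Si](C)(C)C(C)(C)C)cc(OCc2ccc(O[Si](C)(C)C(C)(C)C)cc2)c(C(=O)CC(=O)C(F)(F)F)c1O[Si](C)(C)C(C)(C)C | intermediate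
10 | 2-diazo-1-{2,4-bis(TBSO)-6-[4-(TBSO)benzyloxy]-3-geranylphenyl}ethanone | CC(C)=CCC/C(C)=C/Cc1c(O[Si](C)(C)C(C)(C)C)cc(OCc2ccc(O[Si](C)(C)C(C)(C)C)cc2)c(C(=O)C=[N+]=[N-])c1O[Si](C)(C)C(C)(C)C | intermediate
11 | (2S)-5,7-bis(TBSO)-2-[4-(TBSO)phenyl]-6-geranylchroman-4-one | CC(C)=CCC/C(C)=C/Cc1c(O[Si](C)(C)C(C)(C)C)cc2c(c1O[Si](C)(C)C(C)(C)C)C(=O)C[C@@H](c1ccc(O[Si](C)(C)C(C)(C)C)cc1)O2 | intermediate
12 | bonannione A, (2S)-6-geranyl-5,7-dihydroxy-2-(4-hydroxyphenyl)chroman-4-one | CC(C)=CCC/C(C)=C/Cc1c(O)cc2c(c1O)C(=O)C[C@@H](c1ccc(O)cc1)O2 | target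

Total step count: 8
Longest linear sequence: 7 steps (steps 1, 2, 4, 5, 6, 7, 8)

Steps most likely to fail

Step 7. What may go wrong: the carbene is captured by the lone pair of O1 and the benzyl group then shifts to carbon, or the catalyst fails to tell the two benzylic hydrogens apart, so ring C would form in low yield or low enantiomeric purity. The fallback gives up carbene chemistry and sets C2 by asymmetric conjugate arylation of a chromone. It sets out from 4 and comes back to the route at 11. The open hydroxyl of 4 is masked by Mitsunobu reaction with allyl alcohol (PPh3, DIAD, THF) to give 1-[6-allyloxy-4-(TBSO)-3-geranyl-2-hydroxyphenyl]ethanone F1. The remaining hydroxyl is silylated (TBSOTf, 2,6-lutidine) to give 1-[6-allyloxy-2,4-bis(TBSO)-3-geranylphenyl]ethanone F2. Pd(PPh3)4 with morpholine in THF should remove the allyl group without touching the silyl ethers or the geranyl chain, giving 1-[2,4-bis(TBSO)-3-geranyl-6-hydroxyphenyl]ethanone F3, in which only the oxygen destined to become O1 is free. Condensation with N,N-dimethylformamide dimethyl acetal in toluene at 90 °C should give (E)-3-(dimethylamino)-1-[2,4-bis(TBSO)-3-geranyl-6-hydroxyphenyl]prop-2-en-1-one F4, which should close on silica gel or with pyridinium p-toluenesulfonate, with loss of dimethylamine, to 6-geranyl-5,7-bis(TBSO)chromen-4-one F5. Conjugate addition of commercial 4-(TBSO)phenylboronic acid, catalysed by Pd(OCOCF3)2 and the enantiomer of the pyridine-oxazoline ligand t-BuPyOx that leads to the (S) product (NH4PF6, H2O, 1,2-dichloroethane, 60 °C), should then give 11.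

Step 4. What may go wrong: slow condensation at a hydrogen-bonded phenol, C-benzylation of ring A at its one free position by the readily ionising benzylic oxyphosphonium salt, or partial reaction at the geranyl-flanked hydroxyl. The fallback replaces the redox condensation by SN2 alkylation of the phenoxide. It sets out from 6 and 4 and comes back at 7. Alcohol 6 is converted with CBr4 and PPh3 in CH2Cl2 at 0 °C into 4-(TBSO)benzyl bromide F6, which is used at once with 4 and K2CO3 in acetone at rt; the more crowded, more strongly chelated hydroxyl should again stay free, giving 7.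

Step 6. What may go wrong: migration of the neighbouring silyl group from the aryl oxygen to the enolate oxygen, or loss of that silyl ether during the aqueous amine stage, which would leave a free phenol that diverts the carbene in step 7. The fallback avoids strong base and sets out from 8, coming back at 10. Ketone 8 is condensed with N,N-dimethylformamide dimethyl acetal (or tert-butoxybis(dimethylamino)methane) in toluene at 90–100 °C to give (E)-3-(dimethylamino)-1-{2,4-bis(TBSO)-6-[4-(TBSO)benzyloxy]-3-geranylphenyl}prop-2-en-1-one F7. Diazo transfer to this enaminone with p-ABSA in MeCN at rt, which proceeds by cycloaddition and loss of the N-sulfonyl formamidine, should give 10.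

Further compounds
F1 | step 7 | 1-[6-allyloxy-4-(TBSO)-3-geranyl-2-hydroxyphenyl]ethanone | CC(C)=CCC/C(C)=C/Cc1c(O[Si](C)(C)C(C)(C)C)cc(OCC=C)c(C(C)=O)c1O
F2 | step 7 | 1-[6-allyloxy-2,4-bis(TBSO)-3-geranylphenyl]ethanone | CC(C)=CCC/C(C)=C/Cc1c(O[Si](C)(C)C(C)(C)C)cc(OCC=C)c(C(C)=O)c1O[Si](C)(C)C(C)(C)C
F3 | step 7 | 1-[2,4-bis(TBSO)-3-geranyl-6-hydroxyphenyl]ethanone | CC(C)=CCC/C(C)=C/Cc1c(O[Si](C)(C)C(C)(C)C)cc(O)c(C(C)=O)c1O[Si](C)(C)C(C)(C)C
F4 | step 7 | (E)-3-(dimethylamino)-1-[2,4-bis(TBSO)-3-geranyl-6-hydroxyphenyl]prop-2-en-1-one | CC(C)=CCC/C(C)=C/Cc1c(O[Si](C)(C)C(C)(C)C)cc(O)c(C(=O)/C=C/N(C)C)c1O[Si](C)(C)C(C)(C)C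
F5 | step 7 | 6-geranyl-5,7-bis(TBSO)chromen-4-one | CC(C)=CCC/C(C)=C/Cc1c(O[Si](C)(C)C(C)(C)C)cc2occc(=O)c2c1O[Si](C)(C)C(C)(C)C
F6 | step 4 | 4-(TBSO)benzyl bromide | BrCc1ccc(O[Si](C)(C)C(C)(C)C)cc1
F7 | step 6 | (E)-3-(dimethylamino)-1-{2,4-bis(TBSO)-6-[4-(TBSO)benzyloxy]-3-geranylphenyl}prop-2-en-1-one | CC(C)=CCC/C(C)=C/Cc1c(O[Si](C)(C)C(C)(C)C)cc(OCc2ccc(O[Si](C)(C)C(C)(C)C)cc2)c(C(=O)/C=C/N(C)C)c1O[Si](C)(C)C(C)(C)C
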